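The cyclohexene ring (C1, C10–C14; briarane locants) holds the C12 oxygen and the C2 carbon on quaternary C1 cis and 1,4 to each other, so they can be joined as a lactone bridge. An inverse-demand Diels–Alder reaction of a 3,5-dimethyl-2-pyrone-4-carboxylate with a chiral vinyl ether therefore forms C12–C13 and C14–C1 at once, giving a 2-oxabicyclo[2.2.2]octene that fixes C1 and C12. Hydrogenation from the lactone face then sets C10 and C11, and elimination unveils C13=C14. The lactone is opened to a methyl ketone, a C4–C8/C17/C19 fragment is attached by enolate alkylation, and Nozaki–Hiyama–Kishi macrocyclisation, directed epoxidation, cuprate opening and oxidative lactonisation complete the target.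

Key step: step 5

Remark: locants are briarane locants of the target (C1 quaternary ring-fusion carbon, C2 and C12 acetoxy carbons, C5=C6 and C13=C14 alkenes, C7/C8/C17/C19 lactone); the sense of induction of the auxiliary in step 5 is to be established on the first run, both enantiomers being available; that of the ligand in step 13 is assumed by analogy, and the antipodal controller is equally available.

Step 1
Reactants: 1 di-tert-butyl oxalate
Product: 2 tert-butyl 2-oxobutanoate
Conditions: EtMgBr (1.0 equiv), THF, −78 °C; aq. NH4Cl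
Reagents that add atoms: ethylmagnesium bromide (CC[Mg]Br)
Why: Grignard mono-acylation of a dialkyl oxalate should stop at the α-keto ester because the magnesium hemiketal persists at low temperature.

Step 2
Reactants: 2 tert-butyl 2-oxobutanoate
Product: 3 tert-butyl (3E)-4-(dimethylamino)-3-methyl-2-oxobut-3-enoate
Conditions: Me2NCH(OMe)2, toluene, 80 °C
Reagents that add atoms: N,N-dimethylformamide dimethyl acetal (COC(OC)N(C)C)
Why: The activated methylene of the α-keto ester should condense with the amide acetal to the (E)-enaminone (enaminone formation).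

Step 3
Reactants: 3 enaminone, 4 methyl propanoate
Product: 6 tert-butyl 3,5-dimethyl-2-oxo-2H-pyran-4-carboxylate, via aldol adduct 5 (not isolated)
Conditions: LiN(i-Pr)2, THF, −78 °C, then 3; AcOH–H2O, 60 °C
Reagents that add atoms: none
Why: Aldol addition of the ester enolate to the ketone carbonyl, then acid-induced enamine hydrolysis, dehydration and enol lactonisation onto the methyl ester should give the 2-pyrone, in which no stereocentre survives.

Step 4
Reactants: 7 1-(naphthalen-1-yl)ethan-1-ol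
Product: 8 1-[1-(ethenyloxy)ethyl]naphthalene
Conditions: Hg(OAc)2 (5 mol%), ethyl vinyl ether (solvent), reflux
Reagents that add atoms: ethyl vinyl ether (C=COCC)
Why: Mercury-diacetate-catalysed transfer vinylation should exchange the alcohol into the vinyl ether without touching its stereocentre.

Step 5
Reactants: 6 pyrone, 8 chiral vinyl ether (the enantiomer that delivers the drawn bicycle of 9)
Product: 9 Diels–Alder adduct, tert-butyl 4,6-dimethyl-8-[1-(naphthalen-1-yl)ethoxy]-3-oxo-2-oxabicyclo[2.2.2]oct-5-ene-5-carboxylate (lactone bridge O12–C2, alkene C10=C11, ether on C14 endo)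
Conditions: Eu(fod)3 (5 mol%), CH2Cl2, 13 kbar, 25 °C
Reagents that add atoms: none
Why: This is an inverse-electron-demand Diels–Alder reaction of an electron-poor 2-pyrone with an electron-rich vinyl ether, a known reaction type that retains the CO2 bridge when run cold under pressure. The carbocycle C12–C13–C14–C1–C10–C11 closes by a concerted, asynchronous suprafacial [4+2] cycloaddition in which the nucleophilic CH2 terminus of the enol ether bonds to the electrophilic pyrone C6 (C12) and the alkoxy carbon to pyrone C3 (C1), which fixes the regiochemistry and places the oxygen on C14 next to the quaternary carbon. C12 and C1 are the bridgeheads of one lactone bridge, so O12 must be cis to C2. Their absolute configuration should follow from the pyrone face attacked, controlled by the 1-(1-naphthyl)ethyl auxiliary whose aryl group shields one face of the s-trans enol ether, while C14 is set endo by secondary overlap and is erased later. The step needs reactivity at the hindered C3 terminus without retro-[4+2] loss of CO2, which the C4 ester, the europium Lewis acid, high pressure and room temperature are meant to secure.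

Step 6
Reactants: 9 Diels–Alder adduct
Product: 11 tert-butyl 8-hydroxy-4,6-dimethyl-3-oxo-2-oxabicyclo[2.2.2]octane-5-carboxylate (H10 and H11 syn to the lactone bridge, C14 hydroxyl endo), via unsaturated hydroxy lactone 10 (not isolated)
Conditions: H2 (60 bar), Pd(OH)2/C, EtOAc, 25 °C
Reagents that add atoms: none
Why: Hydrogenolysis of the naphthylic ether and syn hydrogenation of the tetrasubstituted alkene from the open face beside the lactone bridge (the other face is screened by the C13–C14 bridge and its endo oxygen) should set C10 and C11 with both substituents anti to the lactone.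

Step 7
Reactants: 11 saturated hydroxy lactone
Product: 12 tert-butyl (1R,4S,7R,8S)-4,7-dimethyl-3-oxo-2-oxabicyclo[2.2.2]oct-5-ene-8-carboxylate
Conditions: Burgess reagent (MeO2CN–SO2–NEt3 inner salt), toluene, 60 °C
Reagents that add atoms: none
Why: Burgess dehydration is a syn elimination for which the eclipsed C13–H of the rigid bicycle is well placed, and since C1 bears no hydrogen only the C13=C14 alkene can form.

Step 8
Reactants: 12 bicyclic lactone
Product: 13 tert-butyl (1S,2S,5R,6R)-2-acetyl-5-hydroxy-2,6-dimethylcyclohex-3-ene-1-carboxylate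
Conditions: MeLi (1.1 equiv), THF, −78 °C; aq. NH4Cl
Reagents that add atoms: methyllithium (C[Li])
Why: Methyllithium should add once to the strained bridged lactone because the lithium hemiketal persists at −78 °C, releasing the methyl ketone and the C12 alcohol on work-up while the hindered tert-butyl ester is untouched (acyl substitution).

Step 9
Reactants: 14 (2Z)-4-{[tert-butyl(dimethyl)silyl]oxy}but-2-en-1-ol
Product: 15 (2Z)-4-{[tert-butyl(dimethyl)silyl]oxy}but-2-enal
Conditions: Dess–Martin periodinane, NaHCO3, CH2Cl2, 0 °C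
Reagents that add atoms: none
Why: Dess–Martin oxidation of the allylic alcohol should give the enal, whose alkene geometry is reset in the next step.

Step 10
Reactants: 15 enal
Product: 16 (2Z)-4-{[tert-butyl(dimethyl)silyl]oxy}-2-iodobut-2-enal
Conditions: I2, pyridine, CH2Cl2, 0 → 25 °C
Reagents that add atoms: iodine ([I][I])
Why: Pyridine-mediated α-iodination of the enal (conjugate addition, iodination, elimination) should give the thermodynamically preferred (Z)-2-iodoenal with iodine cis to the CH2O group.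

Step 11
Reactants: 17 prop-2-yn-1-ol
Product: 19 (2Z)-3-iodo-2-methylprop-2-en-1-ol, via alkenylmagnesium alkoxide 18 (not isolated)
Conditions: MeMgBr (2.2 equiv), CuI (10 mol%), THF, −10 → 25 °C; then I2, −40 °C
Reagents that add atoms: methylmagnesium bromide (C[Mg]Br); iodine ([I][I])
Why: Copper-catalysed anti carbomagnesiation of the propargylic alkoxide followed by iodinolysis with retention should give the (Z)-iodoalkene.

Step 12
Reactants: 19 (2Z)-3-iodo-2-methylprop-2-en-1-ol
Product: 20 triethyl{[(2Z)-3-iodo-2-methylprop-2-en-1-yl]oxy}silane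
Conditions: Et3SiCl, imidazole, CH2Cl2, 0 °C
Reagents that add atoms: chlorotriethylsilane (CC[Si](Cl)(CC)CC)
Why: Silyl ether formation on the primary allylic alcohol.

Step 13
Reactants: 20 triethylsilyl ether, 16 (Z)-2-iodoenal
Product: 23 (2Z,4S,5Z)-7-{[tert-butyl(dimethyl)silyl]oxy}-5-iodo-2-methyl-1-[(triethylsilyl)oxy]hepta-2,5-dien-4-ol, via alkenyllithium 21 (not isolated), via alkenylzinc bromide 22 (not isolated)
Conditions: t-BuLi (2 equiv), Et2O, −78 °C; ZnBr2; N,N,N′,N′-tetraethylethylenediamine; (−)-MIB [(2S)-3-exo-morpholinoisoborneol] (10 mol%), toluene, −10 °C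
Reagents that add atoms: none
Why: Iodine–lithium exchange with retention, transmetalation to zinc and amino-alcohol-catalysed alkenylzinc addition to the aldehyde, the ligand directing attack to the Si face, should set C7 as (S).

Step 14
Reactants: 23 divinyl carbinol
Product: 24 the 4-O-tert-butyldimethylsilyl ether of 23
Conditions: TBSCl, imidazole, DMF, 25 °C
Reagents that add atoms: tert-butyldimethylsilyl chloride (CC(C)(C)[Si](C)(C)Cl)
Why: Silyl ether formation on the secondary alcohol.

Step 15
Reactants: 24 tris-silyl ether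
Product: 25 (2Z,4S,5Z)-4,7-bis{[tert-butyl(dimethyl)silyl]oxy}-5-iodo-2-methylhepta-2,5-dien-1-ol
Conditions: PPTS, MeOH, 0 °C
Reagents that add atoms: none
Why: Acid methanolysis should cleave the primary triethylsilyl ether far faster than the tert-butyldimethylsilyl ethers.

Step 16
Reactants: 25 primary allylic alcohol
Product: 26 (2Z,4S,5Z)-1-bromo-4,7-bis{[tert-butyl(dimethyl)silyl]oxy}-5-iodo-2-methylhepta-2,5-diene
Conditions: CBr4, PPh3, 2,6-lutidine, CH2Cl2, −20 °C
Reagents that add atoms: tetrabromomethane (BrC(Br)(Br)Br)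
Why: Appel bromination of the primary allylic alcohol by SN2 displacement should proceed without allylic transposition.

Step 17
Reactants: 13 hydroxy methyl ketone, 26 allylic bromide
Product: 28 C3–C4 alkylation product (the acetyl group of 13 extended to the (4Z,6S,7Z)-6,9-bis(silyloxy)-7-iodo-4-methylnona-4,7-dienoyl chain), via dilithium alkoxide enolate 27 (not isolated)
Conditions: LiN(i-Pr)2 (2.2 equiv), THF–DMPU, −78 °C; then 26, −78 → −40 °C
Reagents that add atoms: none
Why: Because C1 is quaternary the methyl ketone has a single enolate, which should be C-alkylated by the allylic bromide beside the unreactive C12 lithium alkoxide (enolate alkylation).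

Step 18
Reactants: 28 alkylated ketone
Product: 29 (2R)-C2,C12-diol
Conditions: (S)-Me-CBS oxazaborolidine (20 mol%), catecholborane, toluene, −78 °C
Reagents that add atoms: none
Why: In this Corey–Bakshi–Shibata reduction the quaternary C1 side is the large group, so the (S)-catalyst should deliver hydride to give the (2R)-alcohol under reagent control.

Step 19
Reactants: 29 diol
Product: 30 C2,C12-bis(tert-butyldimethylsilyl) ether
Conditions: TBSOTf, 2,6-lutidine, CH2Cl2, −78 → −20 °C
Reagents that add atoms: tert-butyldimethylsilyl triflate (CC(C)(C)[Si](C)(C)OS(=O)(=O)C(F)(F)F)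
Why: Silyl ether formation on both secondary alcohols at low temperature should spare the tert-butyl ester.

Step 20
Reactants: 30 tert-butyl ester
Product: 31 C9 aldehyde
Conditions: i-Bu2AlH, CH2Cl2, −78 °C; Rochelle salt
Reagents that add atoms: none
Why: Partial reduction of the tert-butyl ester should stop at the aluminium hemiacetal, stable at −78 °C, which gives the aldehyde on work-up.

Step 21
Reactants: 31 iodo aldehyde
Product: 32 ten-membered (9R)-allylic alcohol with exocyclic C8=C17 (CH2OTBS cis to C9)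
Conditions: CrCl2 (8 equiv), NiCl2 (2 mol%), DMSO–THF, 25 °C, 2 mM
Reagents that add atoms: none
Why: In this Nozaki–Hiyama–Kishi reaction the alkenylchromium species formed under nickel catalysis should add chemoselectively to the aldehyde at high dilution to close the ten-membered ring, Felkin–Anh attack anti to quaternary C1 setting C9 as (R).

Step 22
Reactants: 32 macrocyclic allylic alcohol
Product: 33 8,17-epoxide (epoxide oxygen at C8 as the C8 oxygen of the target)
Conditions: VO(acac)2 (5 mol%), t-BuOOH, CH2Cl2, 0 °C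
Reagents that add atoms: tert-butyl hydroperoxide (CC(C)(C)OO)
Why: In this vanadium-catalysed hydroxyl-directed epoxidation, allylic 1,3-strain from the CH2OTBS group cis to C9 fixes the allylic alcohol conformation, so oxygen should reach the face that gives the C8 configuration of the target, while the other alkenes have no free directing hydroxyl.

Step 23
Reactants: 33 epoxy alcohol
Product: 34 C8,C9-diol with the C17 methyl stereocentre
Conditions: Me2CuLi (5 equiv), Et2O, −30 → 0 °C; aq. NH4Cl
Reagents that add atoms: lithium dimethylcuprate ([Li+].C[Cu-]C)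
Why: SN2 opening of the trisubstituted epoxide by the cuprate at the less substituted C17 with inversion should give the tertiary C8 alcohol and the C17 configuration of the target.

Step 24
Reactants: 34 diol
Product: 35 C8,C9-acetonide
Conditions: 2-methoxypropene, PPTS (cat.), CH2Cl2, 0 °C
Reagents that add atoms: 2-methoxypropene (COC(C)=C)
Why: Acid-catalysed acetonide formation should protect the vicinal diol and leave the silyl ethers intact.

Step 25
Reactants: 35 tetrakis-silyl ether
Product: 36 C2,C7,C12,C19-tetraol acetonide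
Conditions: Bu4NF, THF, 25 °C
Reagents that add atoms: none
Why: Fluoride should cleave all four silyl ethers while the acetonide is stable.

Step 26
Reactants: 36 tetraol
Product: 38 γ-lactone diol (C19 carbonyl, O7), via lactol 37 (not isolated)
Conditions: TEMPO (20 mol%), PhI(OAc)2 (2.5 equiv), CH2Cl2, 25 °C
Reagents that add atoms: none
Why: The oxoammonium oxidant should select the primary C19 alcohol, the aldehyde being trapped by the C7 hydroxyl as a five-membered lactol that is oxidised on to the lactone (oxidative lactonisation).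

Step 27
Reactants: 38 lactone diol
Product: 39 C2,C12-diacetate acetonide
Conditions: Ac2O, pyridine, DMAP (cat.), CH2Cl2, 0 → 25 °C
Reagents that add atoms: acetic anhydride (CC(=O)OC(C)=O)
Why: DMAP-catalysed acetylation of the two free secondary alcohols, the C8 and C9 oxygens being masked.

Step 28
Reactants: 39 diacetate acetonide
Product: 40 target CNP0286823.1
Conditions: AcOH–H2O (4:1), 40 °C
Reagents that add atoms: none
Why: Mild aqueous acid should hydrolyse the acetonide while the acetates and the lactone survive.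

Compound list
1 | di-tert-butyl oxalate | CC(C)(C)OC(=O)C(=O)OC(C)(C)C | starting material
2 | tert-butyl 2-oxobutanoate | CCC(=O)C(=O)OC(C)(C)C | intermediate
3 | tert-butyl (3E)-4-(dimethylamino)-3-methyl-2-oxobut-3-enoate | CN(C)/C=C(\C)C(=O)C(=O)OC(C)(C)C | intermediate
4 | methyl propanoate | CCC(=O)OC | starting material
5 | aldol adduct, 1-tert-butyl 4-methyl 2-[(1E)-1-(dimethylamino)prop-1-en-2-yl]-2-hydroxy-3-methylbutanedioate (diastereomer mixture, not isolated) | CN(C)/C=C(\C)C(O)(C(C)C(=O)OC)C(=O)OC(C)(C)C | intermediate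
6 | tert-butyl 3,5-dimethyl-2-oxo-2H-pyran-4-carboxylate | CC1=COC(=O)C(C)=C1C(=O)OC(C)(C)C | intermediate
7 | 1-(naphthalen-1-yl)ethan-1-ol (one enantiomer; auxiliary stereocentre left unspecified in the SMILES of 7–9) | CC(O)c1cccc2ccccc12 | starting material
8 | 1-[1-(ethenyloxy)ethyl]naphthalene | CC(OC=C)c1cccc2ccccc12 | intermediate
9 | Diels–Alder adduct, tert-butyl 4,6-dimethyl-8-[1-(naphthalen-1-yl)ethoxy]-3-oxo-2-oxabicyclo[2.2.2]oct-5-ene-5-carboxylate, ether endo | O2[C@@H]1C[C@@H](OC(C)c3cccc4ccccc34)[C@@](C2=O)(C)C(C(=O)OC(C)(C)C)=C1C | intermediate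
10 | tert-butyl 8-hydroxy-4,6-dimethyl-3-oxo-2-oxabicyclo[2.2.2]oct-5-ene-5-carboxylate, endo alcohol (not isolated) | O2[C@@H]1C[C@@H](O)[C@@](C2=O)(C)C(C(=O)OC(C)(C)C)=C1C | intermediate
11 | tert-butyl 8-hydroxy-4,6-dimethyl-3-oxo-2-oxabicyclo[2.2.2]octane-5-carboxylate, H5 and H6 syn to the lactone bridge | O2[C@@H]1C[C@@H](O)[C@@](C2=O)(C)[C@H]([C@H]1C)C(=O)OC(C)(C)C | intermediate
12 | tert-butyl (1R,4S,7R,8S)-4,7-dimethyl-3-oxo-2-oxabicyclo[2.2.2]oct-5-ene-8-carboxylate | O2[C@@H]1C=C[C@@](C2=O)(C)[C@H]([C@H]1C)C(=O)OC(C)(C)C | intermediate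
13 | tert-butyl (1S,2S,5R,6R)-2-acetyl-5-hydroxy-2,6-dimethylcyclohex-3-ene-1-carboxylate | O[C@@H]1C=C[C@@](C(C)=O)(C)[C@H]([C@H]1C)C(=O)OC(C)(C)C | intermediate
14 | (2Z)-4-{[tert-butyl(dimethyl)silyl]oxy}but-2-en-1-ol | CC(C)(C)[Si](C)(C)OC/C=C\CO | starting material
15 | (2Z)-4-{[tert-butyl(dimethyl)silyl]oxy}but-2-enal | CC(C)(C)[Si](C)(C)OC/C=C\C=O | intermediate
16 | (2Z)-4-{[tert-butyl(dimethyl)silyl]oxy}-2-iodobut-2-enal | CC(C)(C)[Si](C)(C)OC/C=C(\I)C=O | intermediate
17 | prop-2-yn-1-ol | C#CCO | starting material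
18 | bromomagnesium (2Z)-3-(bromomagnesio)-2-methylprop-2-en-1-olate (not isolated) | Br[Mg]/C=C(/C)CO[Mg]Br | intermediate
19 | (2Z)-3-iodo-2-methylprop-2-en-1-ol | OC/C(C)=C\I | intermediate
20 | triethyl{[(2Z)-3-iodo-2-methylprop-2-en-1-yl]oxy}silane | CC[Si](CC)(CC)OC/C(C)=C\I | intermediate
21 | (Z)-alkenyllithium from 20 (not isolated) | CC[Si](CC)(CC)OC/C(C)=C\[Li] | intermediate
22 | (Z)-alkenylzinc bromide from 21 (not isolated) | CC[Si](CC)(CC)OC/C(C)=C\[Zn]Br | intermediate
23 | (2Z,4S,5Z)-7-{[tert-butyl(dimethyl)silyl]oxy}-5-iodo-2-methyl-1-[(triethylsilyl)oxy]hepta-2,5-dien-4-ol | CC(C)(C)[Si](C)(C)OC/C=C(\I)[C@@H](O)/C=C(/C)CO[Si](CC)(CC)CC | intermediate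
24 | 4-O-tert-butyldimethylsilyl ether of 23 | CC(C)(C)[Si](C)(C)OC/C=C(\I)[C@@H](O[Si](C)(C)C(C)(C)C)/C=C(/C)CO[Si](CC)(CC)CC | intermediate
25 | (2Z,4S,5Z)-4,7-bis{[tert-butyl(dimethyl)silyl]oxy}-5-iodo-2-methylhepta-2,5-dien-1-ol | CC(C)(C)[Si](C)(C)OC/C=C(\I)[C@@H](O[Si](C)(C)C(C)(C)C)/C=C(/C)CO | intermediate
26 | (2Z,4S,5Z)-1-bromo-4,7-bis{[tert-butyl(dimethyl)silyl]oxy}-5-iodo-2-methylhepta-2,5-diene | CC(C)(C)[Si](C)(C)OC/C=C(\I)[C@@H](O[Si](C)(C)C(C)(C)C)/C=C(/C)CBr | intermediate
27 | dilithium C12-alkoxide methyl-ketone enolate of 13 (not isolated) | [Li]O[C@@H]1C=C[C@@](C(=C)O[Li])(C)[C@H]([C@H]1C)C(=O)OC(C)(C)C | intermediate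
28 | tert-butyl (1S,2S,5R,6R)-2-[(4Z,6S,7Z)-6,9-bis{[tert-butyl(dimethyl)silyl]oxy}-7-iodo-4-methylnona-4,7-dienoyl]-5-hydroxy-2,6-dimethylcyclohex-3-ene-1-carboxylate | O[C@@H]1C=C[C@@](C(=O)CC/C(C)=C\[C@H](O[Si](C)(C)C(C)(C)C)/C(I)=C/CO[Si](C)(C)C(C)(C)C)(C)[C@H]([C@H]1C)C(=O)OC(C)(C)C | intermediate
29 | (2R)-alcohol from 28 (C2,C12-diol; other centres as in 28) | O[C@@H]1C=C[C@@]([C@H](O)CC/C(C)=C\[C@H](O[Si](C)(C)C(C)(C)C)/C(I)=C/CO[Si](C)(C)C(C)(C)C)(C)[C@H]([C@H]1C)C(=O)OC(C)(C)C | intermediate
30 | C2,C12-bis(tert-butyldimethylsilyl) ether of 29 | CC(C)(C)[Si](C)(C)O[C@@H]1C=C[C@@]([C@H](O[Si](C)(C)C(C)(C)C)CC/C(C)=C\[C@H](O[Si](C)(C)C(C)(C)C)/C(I)=C/CO[Si](C)(C)C(C)(C)C)(C)[C@H]([C@H]1C)C(=O)OC(C)(C)C | intermediate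
31 | C9 aldehyde from 30 | CC(C)(C)[Si](C)(C)O[C@@H]1C=C[C@@]([C@H](O[Si](C)(C)C(C)(C)C)CC/C(C)=C\[C@H](O[Si](C)(C)C(C)(C)C)/C(I)=C/CO[Si](C)(C)C(C)(C)C)(C)[C@H]([C@H]1C)C=O | intermediate
32 | macrocyclic (1S,2R,5Z,7S,9R,10S,11R,12R)-allylic alcohol, exocyclic C8=C17 with CH2OTBS cis to C9; silyl ethers at O2, O7, O12, O19 | CC(C)(C)[Si](C)(C)O[C@@H]1C=C[C@@]2(C)[C@H]([C@H]1C)[C@@H](O)/C(=C\CO[Si](C)(C)C(C)(C)C)[C@H](/C=C(/C)CC[C@H]2O[Si](C)(C)C(C)(C)C)O[Si](C)(C)C(C)(C)C | intermediate
33 | 8,17-epoxide of 32 (C8 oxygen as in the target, CH2OTBS cis to C9) | CC(C)(C)[Si](C)(C)O[C@@H]1C=C[C@@]2(C)[C@H]([C@H]1C)[C@@H](O)[C@@]3(O[C@@H]3CO[Si](C)(C)C(C)(C)C)[C@H](/C=C(/C)CC[C@H]2O[Si](C)(C)C(C)(C)C)O[Si](C)(C)C(C)(C)C | intermediate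
34 | C8,C9-diol with C17 methyl (C8, C9, C17 arranged as in the target; C19 as CH2OTBS) | CC(C)(C)[Si](C)(C)O[C@@H]1C=C[C@@]2(C)[C@H]([C@H]1C)[C@@H](O)[C@@]([C@@H](C)CO[Si](C)(C)C(C)(C)C)(O)[C@H](/C=C(/C)CC[C@H]2O[Si](C)(C)C(C)(C)C)O[Si](C)(C)C(C)(C)C | intermediate
35 | C8,C9-acetonide of 34 | CC(C)(C)[Si](C)(C)O[C@@H]1C=C[C@@]2(C)[C@H]([C@H]1C)[C@H]3OC(C)(C)O[C@@]3([C@@H](C)CO[Si](C)(C)C(C)(C)C)[C@H](/C=C(/C)CC[C@H]2O[Si](C)(C)C(C)(C)C)O[Si](C)(C)C(C)(C)C | intermediate
36 | C2,C7,C12,C19-tetraol C8,C9-acetonide | O[C@@H]1C=C[C@@]2(C)[C@H]([C@H]1C)[C@H]3OC(C)(C)O[C@@]34[C@H](/C=C(/C)CC[C@H]2O)OC(O)[C@@H]4C | intermediate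
37 | C19 lactol (O7–C19, not isolated) | O[C@@H]1C=C[C@@]2(C)[C@H]([C@H]1C)[C@H]3OC(C)(C)O[C@@]3([C@@H](C)CO)[C@H](/C=C(/C)CC[C@H]2O)O | intermediate
38 | γ-lactone C2,C12-diol C8,C9-acetonide | O[C@@H]1C=C[C@@]2(C)[C@H]([C@H]1C)[C@H]3OC(C)(C)O[C@@]34[C@H](/C=C(/C)CC[C@H]2O)OC(=O)[C@@H]4C | intermediate
39 | C2,C12-diacetate C8,C9-acetonide | CC(=O)O[C@@H]1C=C[C@@]2(C)[C@H]([C@H]1C)[C@H]3OC(C)(C)O[C@@]34[C@H](/C=C(/C)CC[C@H]2OC(C)=O)OC(=O)[C@@H]4C | intermediate
40 | CNP0286823.1, (1S,2R,5Z,7S,8R,9R,10S,11R,12R,17R)-2,12-diacetoxy-8,9-dihydroxybriara-5,13-dien-19,7-olide | CC(=O)O[C@@H]1C=C[C@@]2(C)[C@H]([C@H]1C)[C@@H](O)[C@@]1(O)[C@H](/C=C(/C)CC[C@H]2OC(C)=O)OC(=O)[C@@H]1C | target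

Total step count: 28. Longest linear sequence: 19 steps (steps 1–3, 5–8 and 17–28).

Steps most likely to fail

Step 5. The cycloaddition may stall at the hindered C3 terminus of the pyrone, lose CO2 by retro-[4+2] reaction, or show poor facial selectivity. The fallback sets out from 6 and keeps the [4+2] disconnection but uses a reactive achiral acetylene equivalent. Pyrone 6 and (E)-1,2-bis(phenylsulfonyl)ethene (toluene, 80 °C, or 10 kbar at 25 °C) should give the racemic trans-bis(phenylsulfonyl) adduct F1. Hydrogenation (H2, Pd/C, EtOAc) from the lactone face should give the saturated bis-sulfone F2. Reductive elimination with Na(Hg) and NaH2PO4 in MeOH at −20 °C should give racemic 12, that is 12 together with its enantiomer F3. Preparative HPLC on a chiral stationary phase brings the route back at 12.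

Step 21. Ring closure to the strained ten-membered ring may lose out to intermolecular coupling or reduction of the iodide, and stereocontrol at C9 may be poor. The fallback sets out from 31 and closes the ring by anionic acylation instead. Pinnick oxidation (NaClO2, NaH2PO4, 2-methylbut-2-ene) should give the carboxylic acid F4. Coupling with MeNHOMe·HCl (EDC, i-Pr2NEt) should give the Weinreb amide F5. Iodine–lithium exchange with t-BuLi at −100 °C under high dilution, followed by intramolecular acylation, should give the macrocyclic C9 enone F6. Corey–Bakshi–Shibata reduction with catecholborane and the catalyst enantiomer chosen for the (9R)-alcohol should then set C9 under reagent control and return to the route at 32.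

Step 6. Saturation of the tetrasubstituted alkene may be incomplete, or hydrogen may be delivered from the wrong face. The fallback sets out from 9 and separates the two events. Hydrogenolysis alone (H2, 1 bar, Pd/C) should give 10, which is then isolated. Hydrogen-atom-transfer hydrogenation (Mn(dpm)3, PhSiH3, t-BuOOH, i-PrOH) should reduce the alkene through the C10 radical, which takes up hydrogen from the open lactone face, and return to the route at 11. This fallback makes no new compound (entry F0).

Further compounds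
F1 | step 5 | racemic trans-7,8-bis(phenylsulfonyl) Diels–Alder adduct of 6 (one enantiomer drawn) | O2[C@@H]1[C@H](S(=O)(=O)c3ccccc3)[C@@H](S(=O)(=O)c3ccccc3)[C@@](C2=O)(C)C(C(=O)OC(C)(C)C)=C1C
F2 | step 5 | racemic saturated bis-sulfone from F1 (one enantiomer drawn) | O2[C@@H]1[C@H](S(=O)(=O)c3ccccc3)[C@@H](S(=O)(=O)c3ccccc3)[C@@](C2=O)(C)[C@H]([C@H]1C)C(=O)OC(C)(C)C
F3 | step 5 | enantiomer of 12, tert-butyl (1S,4R,7S,8R)-4,7-dimethyl-3-oxo-2-oxabicyclo[2.2.2]oct-5-ene-8-carboxylate | O2[C@H]1C=C[C@](C2=O)(C)[C@@H]([C@@H]1C)C(=O)OC(C)(C)C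
F4 | step 21 | C9 carboxylic acid from 31 | CC(C)(C)[Si](C)(C)O[C@@H]1C=C[C@@]([C@H](O[Si](C)(C)C(C)(C)C)CC/C(C)=C\[C@H](O[Si](C)(C)C(C)(C)C)/C(I)=C/CO[Si](C)(C)C(C)(C)C)(C)[C@H]([C@H]1C)C(=O)O
F5 | step 21 | C9 N-methoxy-N-methylamide from F4 | CC(C)(C)[Si](C)(C)O[C@@H]1C=C[C@@]([C@H](O[Si](C)(C)C(C)(C)C)CC/C(C)=C\[C@H](O[Si](C)(C)C(C)(C)C)/C(I)=C/CO[Si](C)(C)C(C)(C)C)(C)[C@H]([C@H]1C)C(=O)N(C)OC
F6 | step 21 | macrocyclic C9 enone (C8=C17 exocyclic, CH2OTBS cis to C9) | CC(C)(C)[Si](C)(C)O[C@@H]1C=C[C@@]2(C)[C@H]([C@H]1C)C(=O)/C(=C\CO[Si](C)(C)C(C)(C)C)[C@H](/C=C(/C)CC[C@H]2O[Si](C)(C)C(C)(C)C)O[Si](C)(C)C(C)(C)C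
F0 | step 6 | none | none
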